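Millimolar per second was the unit I began in: solid E enters the solution at a rate, and I wanted to know how long that rate takes to pass the charge through.

| flask | E | temperature | time |
|---|---|---|---|
| Tuesday's | 5.0 mM | 40 °C | 2.0 min |
| Thursday's | 5.0 mM | 55 °C | 2.0 min |
| Saturday's | 5.0 mM | 70 °C | 2.0 min |

    Z → G (k1 = 0.032 s⁻¹, Ea1 = 81.0 kJ mol⁻¹)
    E ⇌ Z, rate k2*(cs2 - [Z]) while solid is left; crystals form when [Z] > cs2 (cs2 = 0.63 mM, k2 = 0.21 s⁻¹)
    Z → D (k3 = 0.010 s⁻¹, Ea3 = 91.0 kJ mol⁻¹)
    (constants at 40 °C)

- given per volume of solution although it is solid: E
- the constants hold at 40 °C; other temperatures follow from the activation energies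
- at the start none of E is in solution
- what has only dissolved of E counts as not reacted

- which flask leads in amount of G, in percent of the E charged ("all alike" within 1.5 percentage points) (Tuesday's / Thursday's / Saturday's / all alike)
- how much G is there at the end, in percent of the E charged: Tuesday's
- how much G is there at the end, in percent of the E charged: Thursday's
- how much G is there at the end, in percent of the E charged: Saturday's

While solid is left, I took Z to be at a quasi-steady state, so its balance reads:

dissolution coefficient × (solubility − Z) = loss constant × Z

The loss constant is the sum of the constants towards G and D, and the throughput is loss constant × Z.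

Tuesday's: loss constant 0.0420 s⁻¹, Z 0.525 mM, throughput 0.0221 mM s⁻¹, clearing time 3.78 min

Thursday's: constants 0.133 s⁻¹ and 0.0494 s⁻¹, loss constant 0.182 s⁻¹, clearing time 1.36 min

Saturday's: constants 0.486 s⁻¹ and 0.212 s⁻¹, loss constant 0.698 s⁻¹, clearing time 0.819 min

The clearing time, the charge of E divided by the throughput while solid is left, is my yardstick for the run.

Tuesday's and Thursday's look nearly the same, with equal charge and time, yet they fall on opposite sides of it. Tuesday's clearing time is longer than the run, so I took G as the selectivity (constant towards G over loss constant) times run over clearing time:

G, Tuesday's = 40.3%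

Thursday's clearing time is shorter than the run, and the last Z then fades in about 5.49 s, less than the time still on the clock. So I took the selectivity itself as the yield of these flasks:

G, Thursday's = 72.9%

G, Saturday's = 69.6%

Saturday's clearing time also lies within the run, but its selectivity is lower than Thursday's, as the D step has the higher activation energy. My lead: Thursday's.

The forecast gave 39%, 72.8% and 69.6% and put Thursday's first, holding that “Thursday's finishes in time and keeps the better selectivity”. Its Tuesday's figure lies below mine.

The flasks gave 39.0%, 72.9% and 69.6% for Tuesday's, Thursday's and Saturday's, with Thursday's in the lead. At 2.00 min, Tuesday's, with a clearing time of 3.78 min, still held 38.3% of the charge as solid E, while Thursday's, with 1.36 min, held 0%. A neighbour like Tuesday's but kept at 15 °C has constants 0.00215 s⁻¹ and 4.82 × 10⁻⁴ s⁻¹, so its loss constant is 0.00263 s⁻¹ and its clearing time 50.8 min, far longer than Tuesday's. Selectivity times run over clearing time gives 3.21% of G there, and that flask read 3.09%.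

The numbers of this flask are made up; the rest is arithmetic.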